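Atoms are numbered as the heavy atoms of the target SMILES. Ring A is the cyclopropane (C6, C20, C21), B the oxepane, C the dihydropyran, D the cycloheptane (C18–C24). The carbinol C24 lies β to acetal carbon C13, so with C13 raised to a lactone carbonyl the ring D bond C18–C24 is an aldol bond. That bond is made last. SmI2 turns a tricyclic α-bromo enol lactone, in which rings A, B and C are complete and C21 carries a 3-oxobutyl chain, into a samarium enolate that attacks the ketone. This closes the trans-fused ring D and sets C18 and C24 at once. Lactone reduction and acetylation finish the synthesis.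

Key step: step 16

Assumption: the configuration is taken exactly as written, so C7 and C19 are cis on ring A (ring B cis-fused), and C22 is trans to C19 and cis to C5 (ring D trans-fused).

Remark: O–C5 is carried as a 4-methoxybenzyl (PMB) ether rather than a silyl ether. Steps 8 and 9 generate the C7 alkoxide 1,3 to O–C5, where a silyl group could migrate and erase the C5/C7 distinction. The PMB ether also keeps the key-step precursor free of O–H groups.

Step 1
Reactants: 1 5-hexen-2-one
Product: 2 2-(but-3-en-1-yl)-2-methyl-1,3-dioxolane
Conditions: HOCH2CH2OH (1.5 equiv), p-TsOH·H2O (1 mol %), toluene, reflux, Dean–Stark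
Reagents that add atoms: ethylene glycol, OCCO
Why: Acid-catalysed ketalisation driven by azeotropic removal of water masks the C24 ketone against the hydrides, ylide and amide base to come, leaves the terminal alkene alone and creates no stereocentre.

Step 2
Reactants: 2 2-(but-3-en-1-yl)-2-methyl-1,3-dioxolane; 3 (E)-crotonaldehyde
Product: 4 (E)-5-(2-methyl-1,3-dioxolan-2-yl)pent-2-enal
Conditions: second-generation Hoveyda–Grubbs catalyst (2 mol %), 3 (4 equiv), CH2Cl2, 40 °C
Reagents that add atoms: none
Why: Olefin cross-metathesis between an unhindered terminal alkene and an electron-poor enal partner favours the cross product, loses a gaseous alkene and should give the E-enal (C20=C21) under thermodynamic control.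

Step 3
Reactants: 4 (E)-5-(2-methyl-1,3-dioxolan-2-yl)pent-2-enal; 5 dimethyl bromomalonate
Product: 6 dimethyl (2R,3R)-2-formyl-3-[2-(2-methyl-1,3-dioxolan-2-yl)ethyl]cyclopropane-1,1-dicarboxylate
Conditions: (S)-2-[diphenyl(trimethylsilyloxy)methyl]pyrrolidine (10 mol %), 2,6-lutidine (1.1 equiv), CH2Cl2, 0 °C → rt
Reagents that add atoms: none
Why: Organocatalytic Michael-initiated ring closure through iminium and then enamine activation: the malonate carbon (C6) adds to C21 on the face of the E-iminium ion left open by the bulky group of the S-catalyst, and the enamine then displaces bromide in a 3-exo-tet closure that keeps C19 and C22 trans, which sets C20 and C21 in the absolute sense of the target.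

Step 4
Reactants: 6 cyclopropane aldehyde diester
Product: 7 (1R,3R)-2,2-bis(methoxycarbonyl)-3-[2-(2-methyl-1,3-dioxolan-2-yl)ethyl]cyclopropane-1-carboxylic acid
Conditions: NaClO2, NaH2PO4, 2-methyl-2-butene, t-BuOH–H2O, 0 °C → rt
Reagents that add atoms: sodium chlorite, [Na+].[O-]Cl=O
Why: Pinnick oxidation is selective for the aldehyde, runs in a phosphate buffer that the dioxolane tolerates, leaves the stereocentres alone and lifts C19 to a carboxylic acid that borohydride will not reduce, so that C19 stays distinct from C5 and C7.

Step 5
Reactants: 7 cyclopropane acid diester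
Product: 9 (1R,5S,6R)-5-(hydroxymethyl)-6-[2-(2-methyl-1,3-dioxolan-2-yl)ethyl]-3-oxabicyclo[3.1.0]hexan-2-one, via dihydroxy acid 8 (not isolated)
Conditions: LiBH4 (5 equiv), THF–MeOH (20:1), 0 → 40 °C; then aq. citric acid (pH 4), rt
Reagents that add atoms: none
Why: Chemoselective borohydride reduction followed by lactonisation: LiBH4 reduces both methyl esters but not the lithium carboxylate formed with its first equivalent, and on acidification only the hydroxymethyl group cis to C19 can close the γ-lactone, so geometry alone tells C7 (lactone) from C5 (free alcohol) and thereby fixes the quaternary stereocentre C6.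

Step 6
Reactants: 9 hydroxy lactone
Product: 10 (1R,5S,6R)-5-[(4-methoxybenzyloxy)methyl]-6-[2-(2-methyl-1,3-dioxolan-2-yl)ethyl]-3-oxabicyclo[3.1.0]hexan-2-one
Conditions: NaH (1.2 equiv), 4-MeOC6H4CH2Cl (1.2 equiv), Bu4NI (10 mol %), DMF, 0 °C → rt
Reagents that add atoms: 4-methoxybenzyl chloride, COc1ccc(CCl)cc1
Why: Williamson etherification of the only free hydroxyl group, whose alkoxide cannot reach the lactone carbonyl because C5 is trans to C19, installs a non-migrating ether that survives every step up to the key step.

Step 7
Reactants: 10 PMB lactone
Product: 11 lactol of 10 (C19–OH, anomer mixture)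
Conditions: iBu2AlH (1.1 equiv), CH2Cl2, −78 °C; aq. potassium sodium tartrate
Reagents that add atoms: none
Why: Partial reduction of a γ-lactone with one equivalent of iBu2AlH stops at the aluminium hemiacetal at −78 °C and gives the lactol on work-up, while ketal and PMB ether are inert.

Step 8
Reactants: 11 lactol
Product: 12 ring A carbinol with CH2OH (C7) cis to the new C20 vinyl group, CH2OPMB (C5) cis to the C21 side chain, vinyl and side chain trans
Conditions: Ph3PCH3Br (3 equiv), KOtBu (2.9 equiv), THF, 0 °C → rt
Reagents that add atoms: methyltriphenylphosphonium bromide, C[P+](c1ccccc1)(c1ccccc1)c1ccccc1.[Br-]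
Why: Wittig methylenation of a lactol, well known for cis-fused cyclopropane lactols of the caronaldehyde type, turns C19 into a vinyl carbon and frees the C7 hydroxyl in the same operation, the cyclopropyl C20–H being too weakly acidic to epimerise.

Step 9
Reactants: 12 ring A carbinol; 13 3-chloro-2-(chloromethyl)prop-1-ene
Product: 14 2-(chloromethyl)allyl ether of 12 (new O8–C9 bond)
Conditions: NaH (1.3 equiv), 13 (5 equiv), Bu4NI (10 mol %), THF–DMF, 0 °C → rt
Reagents that add atoms: none
Why: Williamson etherification with a large excess of the symmetrical bis-allylic chloride gives the mono-ether and brings in C9, C10 and C11 with a leaving group kept on C11.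

Step 10
Reactants: 14 diene ether
Product: 15 bicyclic oxepine chloride (3-oxabicyclo[5.1.0]oct-5-ene; ring B cis-fused to ring A, C10=C19 double bond, CH2Cl = C11 on C10)
Conditions: second-generation Hoveyda–Grubbs catalyst (5 mol %), toluene (2 mM), 80 °C
Reagents that add atoms: none
Why: Ring-closing metathesis of two alkenes held cis on ring A forms the trisubstituted C10=C19 double bond and the seven-membered ring B, allylic chlorides and vinylcyclopropanes both being tolerated by ruthenium carbenes.

Step 11
Reactants: 15 oxepine chloride
Product: 16 bicyclic oxepine enal (as 15, with CHO = C11 on C10)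
Conditions: N-methylmorpholine N-oxide (5 equiv), KI (20 mol %), 4 Å MS, MeCN, 40 °C
Reagents that add atoms: N-methylmorpholine N-oxide, C[N+]1([O-])CCOCC1
Why: Amine N-oxide oxidation of an activated halide (Ganem variant of the Kornblum oxidation): SN2 attack of the oxide oxygen at the primary allylic C11 and base-induced N–O cleavage give the enal directly under nearly neutral conditions.

Step 12
Reactants: 16 oxepine enal; 17 trimethyl(vinyloxy)silane
Product: 19 tricyclic enol lactol (rings A to C; C13–OH anomers; C19 as in the target), via silyl acetal cycloadduct 18 (not isolated)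
Conditions: Yb(fod)3 (10 mol %), 17 (15 equiv, neat), 4 Å MS, 60 °C, sealed tube; then AcOH–THF–H2O (1:8:1), 0 °C
Reagents that add atoms: none
Why: Inverse-electron-demand oxa-Diels–Alder reaction of an enal with an enol ether under mild lanthanide catalysis forms C18–C19 and O12–C13 in one concerted event, without a C10 enolate that could expel O8; the dienophile reaches C19 past the small C20–H, anti to the ring A bonds on the convex face of the bicycle, which sets C19, and brief aqueous acetic acid cleaves only the silyl acetal.

Step 13
Reactants: 19 tricyclic enol lactol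
Product: 20 tricyclic enol lactone ketal
Conditions: nPr4N[RuO4] (5 mol %), N-methylmorpholine N-oxide (1.5 equiv), 4 Å MS, CH2Cl2, 0 °C → rt
Reagents that add atoms: none
Why: Ley–Griffith oxidation converts the lactol into the enol lactone under neutral conditions that spare the enol ether, ketal and PMB groups, and it removes the irrelevant C13 stereocentre.

Step 14
Reactants: 20 tricyclic enol lactone ketal
Product: 22 α-bromo enol lactone ketal (C18 epimers), via silyl ketene acetal 21 (not isolated)
Conditions: Me3SiCl (1.5 equiv), LiN(SiMe3)2 (1.2 equiv), THF, −78 °C; then N-bromosuccinimide (1.05 equiv), −78 °C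
Reagents that add atoms: N-bromosuccinimide, O=C1CCC(=O)N1Br
Why: Electrophilic bromination of a silyl ketene acetal: C18 is the only acidic position while the ketone is masked, the in situ silyl trap keeps the enol-lactone enolate from fragmenting to a ketene, and the ketene acetal is far more nucleophilic toward N-bromosuccinimide than the enol ester double bond, the C18 configuration being irrelevant.

Step 15
Reactants: 22 α-bromo enol lactone ketal
Product: 23 tricyclic α-bromo enol lactone with 3-oxobutyl chain on C21 (PMB ether at O–C5; either C18 epimer)
Conditions: PPTS (20 mol %), acetone–H2O (10:1), 40 °C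
Reagents that add atoms: water, O
Why: Mild acid-catalysed ketal hydrolysis in wet acetone frees the methyl ketone without harming the PMB ether, the enol lactone or the bromide.

Step 16
Reactants: 23 tricyclic α-bromo enol lactone with 3-oxobutyl chain
Product: 26 tetracyclic hydroxy enol lactone PMB ether, via samarium enolate 24 (not isolated), via samarium aldolate 25 (not isolated)
Conditions: SmI2 (2.5 equiv, 0.1 M in THF), slow addition of 23 (final 5 mM), THF, −78 °C; pH 7 phosphate buffer at −78 °C
Reagents that add atoms: none
Why: SmI2 delivers two electrons in turn to the C18–Br bond, so either C18 epimer of 23 converges on one oxygen-bound enolate 24 of trivalent samarium, which adds to the tethered methyl ketone and is held as aldolate 25 until the cold quench; the closest known reaction type is the SmI2-promoted intramolecular Reformatsky reaction of α-halo esters with ketones, which is established for medium-sized carbocycles. Ring D closes in a 7-(enolexo)-exo-trig mode, C18 attacking C24 with the C=O bond outside the new ring. C18 is controlled by the tether, because the link C22–C23–C24 hangs from C21 and can reach the planar enolate only on the face that carries C20, which puts H18 cis to H19. C24 is controlled by chelation, because samarium binds both oxygens in a closed transition state, so O26 ends up on the same side of ring D as C13 and C25 points away. The step needs reduction of C–Br before the ketone and closure before protonation: an α-bromo ester is reduced far more easily than an unactivated dialkyl ketone at −78 °C without HMPA or a proton donor, and 23 carries no O–H group. The price is the strain of a trans-bicyclo[5.1.0]octane, which is why an irreversible low-temperature closure is chosen, while ring B limits rotation about C19–C20 and the transient radical and charge at C18 stay one carbon removed from ring A.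

Step 17
Reactants: 26 tetracyclic hydroxy enol lactone PMB ether
Product: 27 tetracyclic dihydroxy enol lactone (free C5–OH and C24–OH)
Conditions: DDQ (1.3 equiv), CH2Cl2–pH 7 buffer (10:1), 0 °C
Reagents that add atoms: none
Why: Oxidative cleavage of the electron-rich PMB ether with DDQ in a buffered two-phase medium avoids the base or fluoride that could trigger retro-aldol opening of ring D, and the enol ester is too electron-poor to compete.

Step 18
Reactants: 27 tetracyclic dihydroxy enol lactone
Product: 28 tetracyclic enol lactol triol (C13–OH, equilibrating anomers)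
Conditions: iBu2AlH (4 equiv), CH2Cl2–THF, −78 °C; aq. potassium sodium tartrate, 0 °C
Reagents that add atoms: none
Why: Partial reduction of an enol δ-lactone with iBu2AlH at −78 °C, a conversion known for iridoid enol lactones, gives the enol hemiacetal after a neutral tartrate work-up, two equivalents of the hydride being consumed by the hydroxyl groups.

Step 19
Reactants: 28 tetracyclic enol lactol triol
Product: 29 target CNP0250836.2
Conditions: Ac2O (6 equiv), pyridine, 0 °C → rt
Reagents that add atoms: acetic anhydride, CC(=O)OC(C)=O
Why: Acetylation under equilibrating conditions: the lactol anomers interconvert in pyridine, and the one with O14 pseudo-axial on the convex face, trans to the C18–C24 bond, is both favoured by the anomeric effect and acetylated faster, which sets C13, while the primary C5 hydroxyl is esterified and the hindered tertiary O26–H is not.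

Compound list

1 | 5-hexen-2-one | C=CCCC(C)=O | starting material
2 | 2-(but-3-en-1-yl)-2-methyl-1,3-dioxolane | C=CCCC1(C)OCCO1 | intermediate
3 | (E)-crotonaldehyde | C/C=C/C=O | starting material
4 | (E)-5-(2-methyl-1,3-dioxolan-2-yl)pent-2-enal | O=C/C=C/CCC1(C)OCCO1 | intermediate
5 | dimethyl bromomalonate | COC(=O)C(Br)C(=O)OC | starting material
6 | dimethyl (2R,3R)-2-formyl-3-[2-(2-methyl-1,3-dioxolan-2-yl)ethyl]cyclopropane-1,1-dicarboxylate (formyl and side chain trans) | COC(=O)C1(C(=O)OC)[C@H](C=O)[C@H]1CCC2(C)OCCO2 | intermediate
7 | (1R,3R)-2,2-bis(methoxycarbonyl)-3-[2-(2-methyl-1,3-dioxolan-2-yl)ethyl]cyclopropane-1-carboxylic acid | COC(=O)C1(C(=O)OC)[C@H](C(=O)O)[C@H]1CCC2(C)OCCO2 | intermediate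
8 | (1R,3R)-2,2-bis(hydroxymethyl)-3-[2-(2-methyl-1,3-dioxolan-2-yl)ethyl]cyclopropane-1-carboxylic acid (not isolated) | OCC1(CO)[C@H](C(=O)O)[C@H]1CCC2(C)OCCO2 | intermediate
9 | (1R,5S,6R)-5-(hydroxymethyl)-6-[2-(2-methyl-1,3-dioxolan-2-yl)ethyl]-3-oxabicyclo[3.1.0]hexan-2-one | OC[C@@]12COC(=O)[C@@H]1[C@H]2CCC3(C)OCCO3 | intermediate
10 | (1R,5S,6R)-5-[(4-methoxybenzyloxy)methyl]-6-[2-(2-methyl-1,3-dioxolan-2-yl)ethyl]-3-oxabicyclo[3.1.0]hexan-2-one | COc1ccc(COC[C@@]23COC(=O)[C@@H]2[C@H]3CCC4(C)OCCO4)cc1 | intermediate
11 | lactol of 10, (1R,5S,6R)-configured 3-oxabicyclo[3.1.0]hexan-2-ol, anomers at C19 | COc1ccc(COC[C@@]23COC(O)[C@@H]2[C@H]3CCC4(C)OCCO4)cc1 | intermediate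
12 | ring A carbinol: C6 bears CH2OH (C7, cis to the C20 vinyl group) and CH2OPMB (C5, cis to the C21 ketal side chain); vinyl and side chain trans | COc1ccc(COC[C@@]2(CO)[C@H](C=C)[C@H]2CCC3(C)OCCO3)cc1 | intermediate
13 | 3-chloro-2-(chloromethyl)prop-1-ene | C=C(CCl)CCl | starting material
14 | 2-(chloromethyl)allyl ether of 12 at the C7 oxygen (O8) | COc1ccc(COC[C@@]2(COCC(=C)CCl)[C@H](C=C)[C@H]2CCC3(C)OCCO3)cc1 | intermediate
15 | 3-oxabicyclo[5.1.0]oct-5-ene (rings A and B cis-fused) with CH2Cl (C11) on C10, CH2OPMB on C6, ketal side chain on C21 trans to C19 | COc1ccc(COC[C@@]23COCC(CCl)=C[C@@H]2[C@H]3CCC4(C)OCCO4)cc1 | intermediate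
16 | oxepine enal: as 15 with CHO (C11) on C10 | COc1ccc(COC[C@@]23COCC(C=O)=C[C@@H]2[C@H]3CCC4(C)OCCO4)cc1 | intermediate
17 | trimethyl(vinyloxy)silane | C=CO[Si](C)(C)C | starting material
18 | tricyclic cycloadduct, C13–OSiMe3 acetal, C18 anti to ring A at C19 (not isolated) | COc1ccc(COC[C@@]23COCC4=COC(O[Si](C)(C)C)C[C@H]4[C@@H]2[C@H]3CCC5(C)OCCO5)cc1 | intermediate
19 | tricyclic enol lactol, C13–OH anomers, C6, C19, C20, C21 as in the target | COc1ccc(COC[C@@]23COCC4=COC(O)C[C@H]4[C@@H]2[C@H]3CCC5(C)OCCO5)cc1 | intermediate
20 | tricyclic enol lactone ketal (C13=O) | COc1ccc(COC[C@@]23COCC4=COC(=O)C[C@H]4[C@@H]2[C@H]3CCC5(C)OCCO5)cc1 | intermediate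
21 | trimethylsilyl ketene acetal of 20 (C13=C18; not isolated) | COc1ccc(COC[C@@]23COCC4=COC(O[Si](C)(C)C)=C[C@H]4[C@@H]2[C@H]3CCC5(C)OCCO5)cc1 | intermediate
22 | α-bromo enol lactone ketal (Br on C18, both epimers) | COc1ccc(COC[C@@]23COCC4=COC(=O)C(Br)[C@H]4[C@@H]2[C@H]3CCC5(C)OCCO5)cc1 | intermediate
23 | key-step precursor: tricyclic α-bromo enol lactone with 3-oxobutyl chain on C21, PMB ether at O–C5 | COc1ccc(COC[C@@]23COCC4=COC(=O)C(Br)[C@H]4[C@@H]2[C@H]3CCC(C)=O)cc1 | intermediate
24 | samarium enolate of the lactone (C13=C18, O–SmI2; not isolated) | COc1ccc(COC[C@@]23COCC4=COC(O[Sm](I)I)=C[C@H]4[C@@H]2[C@H]3CCC(C)=O)cc1 | intermediate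
25 | samarium aldolate (O26–SmI2; not isolated) | COc1ccc(COC[C@@]23COCC4=COC(=O)[C@@H]5[C@H]4[C@@H]2[C@H]3CC[C@]5(C)O[Sm](I)I)cc1 | intermediate
26 | key-step product: tetracyclic hydroxy enol lactone PMB ether; H18 cis to H19, O26 syn to C13, ring D trans-fused to ring A | COc1ccc(COC[C@@]23COCC4=COC(=O)[C@@H]5[C@H]4[C@@H]2[C@H]3CC[C@]5(C)O)cc1 | intermediate
27 | tetracyclic dihydroxy enol lactone | OC[C@@]12COCC3=COC(=O)[C@@H]4[C@H]3[C@@H]1[C@H]2CC[C@]4(C)O | intermediate
28 | tetracyclic enol lactol triol (C13 anomers) | OC[C@@]12COCC3=COC(O)[C@@H]4[C@H]3[C@@H]1[C@H]2CC[C@]4(C)O | intermediate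
29 | CNP0250836.2: diacetate with O14 trans to the C18–C24 bond | CC(=O)OC[C@@]12COCC3=CO[C@H](OC(C)=O)[C@@H]4[C@H]3[C@@H]1[C@H]2CC[C@]4(C)O | target

Total step count: 19. Longest linear sequence: 19 steps (from 1).

Steps most likely to fail

**Step 16 (key step).**
- Process at risk: the transition state already carries much of the strain of the trans A/D fusion. Closure may therefore be outrun by protonation of the enolate (net debromination), or the aldolate may revert on warming.
- Fallback: a Mukaiyama-type closure onto an oxocarbenium ion replaces a metal enolate adding to a ketone. It sets out from 20. The silyl ketene acetal 21 is generated as in step 14, freed from salts by a non-aqueous work-up and exposed to Me3SiOTf in CH2Cl2 at −78 °C. The dioxolane opens to a far more electrophilic oxocarbenium ion at C24, which C18 captures irreversibly. After work-up this gives the tetracyclic 2-hydroxyethyl ether F1, a product that cannot undergo retro-aldol cleavage. Appel iodination (I2, PPh3, imidazole) gives the tetracyclic 2-iodoethyl ether F2. Zinc dust in THF–AcOH then fragments F2 reductively to 26, where the route is rejoined.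

**Step 12.**
- Process at risk: the trisubstituted heterodiene may react too slowly with a singly oxygenated dienophile, and 1,2-addition of the silyl enol ether to the aldehyde may compete.
- Fallback: the two carbons are delivered by conjugate addition at the ester oxidation level and the ring is closed by dehydrative enol-lactonisation, so no lactol and no oxidation are needed. It sets out from 16. Heating with 1,1-diethoxyethene, a ketene acetal far more nucleophilic than an enol ether, gives the cyclic orthoester F3. A pH 5 buffer opens it to the aldehyde ethyl ester F4 (C10 epimers, of no consequence). Me3SnOH in 1,2-dichloroethane cleaves the ester without the base that could expel O8 and gives the aldehyde acid F5. Ac2O with NaOAc, the classical cyclodehydration of 5-oxo acids, closes 20, where the route is rejoined.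

**Step 18.**
- Process at risk: ring–chain tautomerism of the free lactol exposes a β-hydroxy aldehyde (C13, C18, C24) whose retro-aldol cleavage would release the strain of ring D. It also exposes a β-alkoxy aldehyde (C11, C10, C9–O8) open to elimination. Collapse of the aluminium hemiacetal with over-reduction is a further loss channel.
- Fallback: reductive acetylation in one flask. It sets out from 27. After iBu2AlH at −78 °C, pyridine, DMAP and Ac2O are added at −78 °C before any water. The aluminium hemiacetal and the C5 alkoxide are then acetylated directly, and the route is rejoined at 29 without 28 ever being liberated. The anomeric outcome would then reflect the face of hydride delivery rather than equilibration and would have to be checked.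

Further compounds

F1 | step 16 | tetracyclic 2-hydroxyethyl ether (O26–CH2CH2OH) | COc1ccc(COC[C@@]23COCC4=COC(=O)[C@@H]5[C@H]4[C@@H]2[C@H]3CC[C@]5(C)OCCO)cc1
F2 | step 16 | tetracyclic 2-iodoethyl ether (O26–CH2CH2I) | COc1ccc(COC[C@@]23COCC4=COC(=O)[C@@H]5[C@H]4[C@@H]2[C@H]3CC[C@]5(C)OCCI)cc1
F3 | step 12 | cyclic orthoester (2,2-diethoxy cycloadduct at C13) | COc1ccc(COC[C@@]23COCC4=COC(OCC)(OCC)C[C@H]4[C@@H]2[C@H]3CCC5(C)OCCO5)cc1
F4 | step 12 | aldehyde ethyl ester (CHO on C10, CH2CO2Et on C19) | COc1ccc(COC[C@@]23COCC(C=O)[C@@H](CC(=O)OCC)[C@@H]2[C@H]3CCC4(C)OCCO4)cc1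
F5 | step 12 | aldehyde acid (CHO on C10, CH2CO2H on C19) | COc1ccc(COC[C@@]23COCC(C=O)[C@@H](CC(=O)O)[C@@H]2[C@H]3CCC4(C)OCCO4)cc1
F0 | step 18 | none | none
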